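**Retrosynthetic overview**
1. Target 17 ← hydrogenolysis of hepta-benzyl ester 16 ← esterification of 3'-phenol 14 with tri-O-benzylgallic acid 15. O3' is the only phenol carried as a MOM acetal instead of a benzyl ether, which marks it for galloylation.
2. Structural feature used: O1 links aromatic C8a of ring A to the benzylic stereocentre C2. Making O1–C8a last (13 ← bromo alcohol 12, Pd-catalysed aryl etherification) closes ring C without touching the sp3 stereocentres C2 and C3.
3. 12 ← anti (1R,2S) diol monoether, made by forming C4–C4a: the erythro epoxy silyl ether 5 is opened at its CH2 terminus by aryl Grignard 9. The bromine must sit ortho to C4a and meta to O5 and O7, a position electrophilic bromination of the coupled arene cannot reach, so it is carried in from 5-bromoresorcinol.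
4. 5 ← Sharpless kinetic-resolution epoxidation of racemic aryl vinyl carbinol 3 (sets C2 and C3) ← aldehyde 1; 9 ← 5-bromoresorcinol 6 by dibenzylation and iodination.
5. Ring order: rings A, B and the galloyl ring are bought as aromatics; ring C is the only ring formed (step 10).

Key step: step 10

Assumption: 3,4,5-tris(benzyloxy)benzoic acid (benzyl-protected gallic acid) and D-(−)-diisopropyl tartrate are taken as purchasable.

Step 1
Reactants: 1 4-(benzyloxy)-3-hydroxybenzaldehyde
Product: 2 4-(benzyloxy)-3-(methoxymethoxy)benzaldehyde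
Conditions: MOMCl, iPr2NEt, CH2Cl2, 0 °C → rt
Reagents that add atoms: chloromethyl methyl ether (MOMCl), COCCl
Why: Williamson-type O-alkylation of the only phenol with the reactive chloromethyl ether gives the MOM acetal, the one phenol protecting group in the route that is not a benzyl ether, so it marks O3' for the later galloylation.

Step 2
Reactants: 2 4-(benzyloxy)-3-(methoxymethoxy)benzaldehyde
Product: 3 rac-1-[4-(benzyloxy)-3-(methoxymethoxy)phenyl]prop-2-en-1-ol
Conditions: CH2=CHMgBr, THF, −78 → 0 °C; aq. NH4Cl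
Reagents that add atoms: vinylmagnesium bromide, C=C[Mg]Br
Why: Grignard 1,2-addition of the vinyl nucleophile to the aldehyde gives the racemic aryl vinyl carbinol carrying the future C2 (carbinol), C3 and C4 (vinyl), and no stereocontrol is sought because the next step resolves the carbinol.

Step 3
Reactants: 3 rac-1-[4-(benzyloxy)-3-(methoxymethoxy)phenyl]prop-2-en-1-ol
Product: 4 (R)-[4-(benzyloxy)-3-(methoxymethoxy)phenyl][(2S)-oxiran-2-yl]methanol
Conditions: Ti(OiPr)4 (0.2 equiv), D-(−)-diisopropyl tartrate (0.24 equiv), t-BuOOH (0.45 equiv, anhydrous), 4 Å MS, CH2Cl2, −20 °C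
Reagents that add atoms: tert-butyl hydroperoxide, CC(C)(C)OO
Why: Sharpless asymmetric epoxidation used as a kinetic resolution: with D-(−)-tartrate the (S)-carbinol (aryl outranks vinyl) is the fast-reacting enantiomer and is epoxidised on the face that gives the erythro (anti) epoxy alcohol, so the carbinol centre (later C2, R in 4) is selected from the racemate and the epoxide carbon (later C3, S) is set by the chiral titanium tartrate, while the (R)-enantiomer of 3 stays unreacted and is removed by chromatography.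

Step 4
Reactants: 4 (R)-[4-(benzyloxy)-3-(methoxymethoxy)phenyl][(2S)-oxiran-2-yl]methanol
Product: 5 (2S)-2-[(R)-[4-(benzyloxy)-3-(methoxymethoxy)phenyl](triisopropylsilyloxy)methyl]oxirane
Conditions: TIPSOTf, 2,6-lutidine, CH2Cl2, −78 → 0 °C
Reagents that add atoms: triisopropylsilyl trifluoromethanesulfonate, CC(C)[Si](OS(=O)(=O)C(F)(F)F)(C(C)C)C(C)C
Why: Silyl ether formation with the silyl triflate and a hindered pyridine base caps the carbinol without opening the neighbouring epoxide, and the bulky triisopropylsilyl group is chosen because it resists 1,2 O-to-O migration in the later base-mediated benzylation.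

Step 5
Reactants: 6 5-bromoresorcinol
Product: 7 1,3-bis(benzyloxy)-5-bromobenzene
Conditions: BnBr, K2CO3, DMF, 60 °C
Reagents that add atoms: benzyl bromide, BrCc1ccccc1
Why: Double Williamson ether synthesis on the two phenols, with the bromine (meta to both oxygens, exactly as C8a is to O5 and O7 in ring A) inert under these conditions.

Step 6
Reactants: 7 1,3-bis(benzyloxy)-5-bromobenzene
Product: 8 1,5-bis(benzyloxy)-3-bromo-2-iodobenzene
Conditions: NIS, TFA (cat.), MeCN, 0 °C → rt, dark
Reagents that add atoms: N-iodosuccinimide, O=C1CCC(=O)N1I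
Why: Electrophilic aromatic iodination by acid-activated NIS should go to the position para to one benzyloxy group and ortho to the other (between Br and OBn) in preference to the more congested position flanked by two benzyloxy groups, placing iodine on the carbon that becomes C4a.

Step 7
Reactants: 8 1,5-bis(benzyloxy)-3-bromo-2-iodobenzene; 5 (2S)-2-[(R)-[4-(benzyloxy)-3-(methoxymethoxy)phenyl](triisopropylsilyloxy)methyl]oxirane
Product: 10 (1R,2S)-1-[4-(benzyloxy)-3-(methoxymethoxy)phenyl]-3-[2,4-bis(benzyloxy)-6-bromophenyl]-1-(triisopropylsilyloxy)propan-2-ol, via arylmagnesium chloride 9 (not isolated)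
Conditions: 8 (1.5 equiv), iPrMgCl·LiCl, THF, −40 °C; then CuI (10 mol%), 5, −40 → −10 °C; aq. NH4Cl
Reagents that add atoms: isopropylmagnesium chloride–lithium chloride, CC(C)[Mg]Cl.[Li+].[Cl-] (supplies Mg and Cl of intermediate 9 only; none of its atoms stays in 10)
Why: Iodine–magnesium exchange is much faster than bromine–magnesium exchange and at −40 °C the ortho-bromoaryl Grignard 9 should not yet eliminate to an aryne, and CuI catalysis then steers it to SN2 attack at the unhindered CH2 terminus of the epoxide (copper-catalysed Grignard epoxide opening), which forms C4–C4a and frees O3 as the alcohol without touching either stereocentre.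

Step 8
Reactants: 10 (1R,2S)-1-[4-(benzyloxy)-3-(methoxymethoxy)phenyl]-3-[2,4-bis(benzyloxy)-6-bromophenyl]-1-(triisopropylsilyloxy)propan-2-ol
Product: 11 [(1R,2S)-2-(benzyloxy)-1-[4-(benzyloxy)-3-(methoxymethoxy)phenyl]-3-[2,4-bis(benzyloxy)-6-bromophenyl]propoxy]triisopropylsilane
Conditions: NaH, BnBr, Bu4NI (cat.), THF/DMF, 0 °C → rt
Reagents that add atoms: benzyl bromide, BrCc1ccccc1
Why: Williamson etherification of the sodium alkoxide with benzyl bromide (iodide catalysis) blocks O3 so that it cannot later close a five-membered ring onto C8a, and the C–O bond at the stereocentre is not broken.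

Step 9
Reactants: 11 [(1R,2S)-2-(benzyloxy)-1-[4-(benzyloxy)-3-(methoxymethoxy)phenyl]-3-[2,4-bis(benzyloxy)-6-bromophenyl]propoxy]triisopropylsilane
Product: 12 (1R,2S)-2-(benzyloxy)-1-[4-(benzyloxy)-3-(methoxymethoxy)phenyl]-3-[2,4-bis(benzyloxy)-6-bromophenyl]propan-1-ol
Conditions: Bu4NF, THF, 0 °C → rt
Reagents that add atoms: none
Why: Fluoride-driven desilylation (strong Si–F bond) frees the benzylic hydroxyl, while the MOM acetal, the benzyl ethers and the aryl bromide are inert to Bu4NF.

Step 10
Reactants: 12 (1R,2S)-2-(benzyloxy)-1-[4-(benzyloxy)-3-(methoxymethoxy)phenyl]-3-[2,4-bis(benzyloxy)-6-bromophenyl]propan-1-ol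
Product: 13 (2R,3S)-3,5,7-tris(benzyloxy)-2-[4-(benzyloxy)-3-(methoxymethoxy)phenyl]chromane
Conditions: Pd(OAc)2 (5 mol%), 2-(di-tert-butylphosphino)-1,1'-binaphthyl (6 mol%), Cs2CO3, toluene, 70 °C
Reagents that add atoms: none
Why: Pd(OAc)2 is reduced in situ to a zerovalent palladium–phosphine complex that inserts into the C8a–Br bond, and Cs2CO3 then turns the benzylic hydroxyl into an alkoxide bound to divalent palladium, giving a seven-membered aryl(alkoxo)palladacycle. C(aryl)–O reductive elimination from this chelate forms O1–C8a and closes the six-membered ring C; the mode of closure is an intramolecular Buchwald–Hartwig etherification, a reaction type known for secondary alcohols tethered ortho to aryl bromides and giving chromans. No stereocentre is created and no bond to C2 or C3 is made or broken, so the (1R,2S) anti arrangement of 12 is carried unchanged into the (2R,3S) trans arrangement of 13. The step needs reductive elimination to outrun beta-hydride loss from the benzylic alkoxide (which would give the aryl ketone and the debrominated arene), and the bulky electron-rich di-tert-butylphosphino biaryl ligand together with the intramolecular setting is there to secure this. Ring-size selectivity is secured by the substrate, because O3 is benzylated and the hydroxyl on C2 is the only free one, and the C–Br bond is meta to both benzyloxy groups with a single ortho substituent, so oxidative addition is not retarded.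

Step 11
Reactants: 13 (2R,3S)-3,5,7-tris(benzyloxy)-2-[4-(benzyloxy)-3-(methoxymethoxy)phenyl]chromane
Product: 14 2-(benzyloxy)-5-[(2R,3S)-3,5,7-tris(benzyloxy)chroman-2-yl]phenol
Conditions: conc. aq. HCl (few equiv), MeOH/THF, 45 °C
Reagents that add atoms: none
Why: Acid-catalysed methanolysis of the aryl MOM acetal (the oxocarbenium fragment is trapped by methanol as dimethoxymethane) frees O3' only, since benzyl ethers and the chroman ring are stable to dilute HCl at this temperature.

Step 12
Reactants: 14 2-(benzyloxy)-5-[(2R,3S)-3,5,7-tris(benzyloxy)chroman-2-yl]phenol; 15 3,4,5-tris(benzyloxy)benzoic acid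
Product: 16 2-(benzyloxy)-5-[(2R,3S)-3,5,7-tris(benzyloxy)chroman-2-yl]phenyl 3,4,5-tris(benzyloxy)benzoate
Conditions: DCC, DMAP (cat.), CH2Cl2, rt
Reagents that add atoms: none
Why: Steglich esterification, in which the acid activated by the carbodiimide and DMAP acylates the single free hydroxyl (the 3'-phenol), so the galloyl unit lands regioselectively on O3'.

Step 13
Reactants: 16 2-(benzyloxy)-5-[(2R,3S)-3,5,7-tris(benzyloxy)chroman-2-yl]phenyl 3,4,5-tris(benzyloxy)benzoate
Product: 17 2-hydroxy-5-[(2R,3S)-3,5,7-trihydroxychroman-2-yl]phenyl 3,4,5-trihydroxybenzoate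
Conditions: H2 (1 atm), Pd(OH)2/C, THF/EtOAc, rt
Reagents that add atoms: none
Why: Catalytic hydrogenolysis cleaves all seven benzyl ethers while the aryl ester and the cyclic C2–O1 ether of the chroman are expected to persist, and a neutral aprotic medium is chosen to avoid a shift of the galloyl group from O3' to the newly freed O4' and to leave C2 and C3 untouched.

**Compound list**
1 | 4-(benzyloxy)-3-hydroxybenzaldehyde | O=Cc1ccc(OCc2ccccc2)c(O)c1 | starting material
2 | 4-(benzyloxy)-3-(methoxymethoxy)benzaldehyde | COCOc1cc(C=O)ccc1OCc1ccccc1 | intermediate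
3 | rac-1-[4-(benzyloxy)-3-(methoxymethoxy)phenyl]prop-2-en-1-ol | COCOc1cc(C(O)C=C)ccc1OCc1ccccc1 | intermediate
4 | (R)-[4-(benzyloxy)-3-(methoxymethoxy)phenyl][(2S)-oxiran-2-yl]methanol | COCOc1cc(ccc1OCc1ccccc1)[C@@H](O)[C@@H]1CO1 | intermediate
5 | (2S)-2-[(R)-[4-(benzyloxy)-3-(methoxymethoxy)phenyl](triisopropylsilyloxy)methyl]oxirane | COCOc1cc(ccc1OCc1ccccc1)[C@@H](O[Si](C(C)C)(C(C)C)C(C)C)[C@@H]1CO1 | intermediate
6 | 5-bromoresorcinol | Oc1cc(O)cc(Br)c1 | starting material
7 | 1,3-bis(benzyloxy)-5-bromobenzene | Brc1cc(OCc2ccccc2)cc(OCc2ccccc2)c1 | intermediate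
8 | 1,5-bis(benzyloxy)-3-bromo-2-iodobenzene | Brc1cc(OCc2ccccc2)cc(OCc2ccccc2)c1I | intermediate
9 | [2,4-bis(benzyloxy)-6-bromophenyl]magnesium chloride | Cl[Mg]c1c(Br)cc(OCc2ccccc2)cc1OCc1ccccc1 | intermediate (not isolated)
10 | (1R,2S)-1-[4-(benzyloxy)-3-(methoxymethoxy)phenyl]-3-[2,4-bis(benzyloxy)-6-bromophenyl]-1-(triisopropylsilyloxy)propan-2-ol | COCOc1cc(ccc1OCc1ccccc1)[C@@H](O[Si](C(C)C)(C(C)C)C(C)C)[C@@H](O)Cc1c(Br)cc(OCc2ccccc2)cc1OCc1ccccc1 | intermediate
11 | [(1R,2S)-2-(benzyloxy)-1-[4-(benzyloxy)-3-(methoxymethoxy)phenyl]-3-[2,4-bis(benzyloxy)-6-bromophenyl]propoxy]triisopropylsilane | COCOc1cc(ccc1OCc1ccccc1)[C@@H](O[Si](C(C)C)(C(C)C)C(C)C)[C@@H](OCc1ccccc1)Cc1c(Br)cc(OCc2ccccc2)cc1OCc1ccccc1 | intermediate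
12 | (1R,2S)-2-(benzyloxy)-1-[4-(benzyloxy)-3-(methoxymethoxy)phenyl]-3-[2,4-bis(benzyloxy)-6-bromophenyl]propan-1-ol | COCOc1cc(ccc1OCc1ccccc1)[C@@H](O)[C@@H](OCc1ccccc1)Cc1c(Br)cc(OCc2ccccc2)cc1OCc1ccccc1 | intermediate (key-step precursor)
13 | (2R,3S)-3,5,7-tris(benzyloxy)-2-[4-(benzyloxy)-3-(methoxymethoxy)phenyl]chromane | COCOc1cc([C@H]2Oc3cc(OCc4ccccc4)cc(OCc4ccccc4)c3C[C@@H]2OCc2ccccc2)ccc1OCc1ccccc1 | intermediate (key-step product)
14 | 2-(benzyloxy)-5-[(2R,3S)-3,5,7-tris(benzyloxy)chroman-2-yl]phenol | Oc1cc([C@H]2Oc3cc(OCc4ccccc4)cc(OCc4ccccc4)c3C[C@@H]2OCc2ccccc2)ccc1OCc1ccccc1 | intermediate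
15 | 3,4,5-tris(benzyloxy)benzoic acid | OC(=O)c1cc(OCc2ccccc2)c(OCc2ccccc2)c(OCc2ccccc2)c1 | starting material
16 | 2-(benzyloxy)-5-[(2R,3S)-3,5,7-tris(benzyloxy)chroman-2-yl]phenyl 3,4,5-tris(benzyloxy)benzoate | O=C(Oc1cc([C@H]2Oc3cc(OCc4ccccc4)cc(OCc4ccccc4)c3C[C@@H]2OCc2ccccc2)ccc1OCc1ccccc1)c1cc(OCc2ccccc2)c(OCc2ccccc2)c(OCc2ccccc2)c1 | intermediate
17 | 2-hydroxy-5-[(2R,3S)-3,5,7-trihydroxychroman-2-yl]phenyl 3,4,5-trihydroxybenzoate | O=C(Oc1cc([C@H]2Oc3cc(O)cc(O)c3C[C@@H]2O)ccc1O)c1cc(O)c(O)c(O)c1 | target

Total step count: 13. Longest linear sequence: 11 steps (steps 1–4 and 7–13); steps 5 and 6 form the ring-A branch.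

**Steps most likely to fail**

Step 10 (key step). The palladium alkoxide may lose a beta-hydride faster than it forms the C–O bond, which would oxidise the carbinol to the ketone and reduce the C–Br bond. The fallback sets out from 12 and comes back at 13, and it turns the arene into the nucleophilic partner. Miyaura borylation of 12 (B2pin2, Pd(dppf)Cl2, KOAc, dioxane, 80 °C; the weak base forms no alkoxide) should give (1R,2S)-2-(benzyloxy)-1-[4-(benzyloxy)-3-(methoxymethoxy)phenyl]-3-[2,4-bis(benzyloxy)-6-(4,4,5,5-tetramethyl-1,3,2-dioxaborolan-2-yl)phenyl]propan-1-ol F1. An oxidative Chan–Lam etherification (Cu(OAc)2, pyridine, 4 Å MS, air, CH2Cl2, rt to 40 °C) then joins O1 to C8a through an arylcopper species instead of a palladium alkoxide, again without touching C2 or C3, and gives 13.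

Step 7. The arylmagnesium reagent may be lost by elimination to an aryne or by protonation before it reaches the epoxide, and a doubly ortho-substituted aryl attacks the epoxide slowly. The fallback sets out from 5 and 7 and comes back at 10, and it reverses the polarity at C4. Periodic acid cleavage of the epoxide of 5 (H5IO6, THF/Et2O, 0 °C) should give (2R)-2-[4-(benzyloxy)-3-(methoxymethoxy)phenyl]-2-(triisopropylsilyloxy)acetaldehyde F2. Vilsmeier–Haack formylation of 7 (POCl3, DMF) should go between Br and OBn to give 2,4-bis(benzyloxy)-6-bromobenzaldehyde F3. NaBH4 in MeOH/THF then gives [2,4-bis(benzyloxy)-6-bromophenyl]methanol F4, and SOCl2 in CH2Cl2 at 0 °C gives 1,5-bis(benzyloxy)-3-bromo-2-(chloromethyl)benzene F5. Zinc dust with LiCl in THF inserts only into the benzylic C–Cl bond to give [2,4-bis(benzyloxy)-6-bromobenzyl]zinc chloride F6, which is not isolated. F6 adds to aldehyde F2 under Felkin–Anh control (the bulky, non-chelating silyloxy group anti to the incoming nucleophile) to give the anti alcohol 10; any syn isomer would be removed by chromatography.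

Step 3. The epoxy alcohol is the product of the resolution, so its enantiomeric purity falls as conversion nears one half, and the Lewis-acidic titanium reagent may open the electron-rich epoxy carbinol. The fallback sets out from 3 and comes back at 4, and it separates resolution from epoxidation. Lipase-catalysed acylation (immobilised Candida antarctica lipase B, vinyl acetate, MTBE, 30 °C) should leave (1S)-1-[4-(benzyloxy)-3-(methoxymethoxy)phenyl]prop-2-en-1-ol F7 unreacted, while the (R)-enantiomer is converted into (1R)-1-[4-(benzyloxy)-3-(methoxymethoxy)phenyl]prop-2-en-1-yl acetate F8, which is separated. F7 is then epoxidised to full conversion with the matched reagent (Ti(OiPr)4, D-(−)-diisopropyl tartrate, t-BuOOH, 4 Å MS, CH2Cl2, −20 °C), where reagent and substrate control both favour the erythro epoxide 4.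

**Further compounds**
F1 | step 10 | (1R,2S)-2-(benzyloxy)-1-[4-(benzyloxy)-3-(methoxymethoxy)phenyl]-3-[2,4-bis(benzyloxy)-6-(4,4,5,5-tetramethyl-1,3,2-dioxaborolan-2-yl)phenyl]propan-1-ol | COCOc1cc(ccc1OCc1ccccc1)[C@@H](O)[C@@H](OCc1ccccc1)Cc1c(B2OC(C)(C)C(C)(C)O2)cc(OCc2ccccc2)cc1OCc1ccccc1
F2 | step 7 | (2R)-2-[4-(benzyloxy)-3-(methoxymethoxy)phenyl]-2-(triisopropylsilyloxy)acetaldehyde | COCOc1cc(ccc1OCc1ccccc1)[C@@H](O[Si](C(C)C)(C(C)C)C(C)C)C=O
F3 | step 7 | 2,4-bis(benzyloxy)-6-bromobenzaldehyde | O=Cc1c(Br)cc(OCc2ccccc2)cc1OCc1ccccc1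
F4 | step 7 | [2,4-bis(benzyloxy)-6-bromophenyl]methanol | OCc1c(Br)cc(OCc2ccccc2)cc1OCc1ccccc1
F5 | step 7 | 1,5-bis(benzyloxy)-3-bromo-2-(chloromethyl)benzene | ClCc1c(Br)cc(OCc2ccccc2)cc1OCc1ccccc1
F6 | step 7 | [2,4-bis(benzyloxy)-6-bromobenzyl]zinc chloride | Cl[Zn]Cc1c(Br)cc(OCc2ccccc2)cc1OCc1ccccc1
F7 | step 3 | (1S)-1-[4-(benzyloxy)-3-(methoxymethoxy)phenyl]prop-2-en-1-ol | COCOc1cc(ccc1OCc1ccccc1)[C@@H](O)C=C
F8 | step 3 | (1R)-1-[4-(benzyloxy)-3-(methoxymethoxy)phenyl]prop-2-en-1-yl acetate | COCOc1cc(ccc1OCc1ccccc1)[C@H](OC(C)=O)C=C
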